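Readings and results are simulated with constants of no real substance.

I decide to reckon both flasks by a single number read from the two earlier runs, and to bracket each answer before trusting it.

| setting | Sunday's | Wednesday's | zeta | delta |
|---|---|---|---|---|
| X | 16 mM | 16 mM | 16 mM | 16 mM |
| J | 24 mM | 39 mM | 60.0 mM | 28.8 mM |
| remark | run made earlier | run made earlier |  |  |
| time |  |  | 0.25 h | 1.0 h |

- Sunday's (time / min: G / %, X / %): 12.0: 8.7, 4.7; 25.0: 12.3, 2.3; 40.0: 13.7, 0.2; 50.0: 14.1, 1.0; 60.0: 14.1, 0.2
- Wednesday's (time / min: G / %, X / %): 5.00: 9.1, 10.6; 10.0: 15.1, 4.4; 15.0: 17.5, 2.7; 30.0: 20.3, 0.3; 60.0: 19.6, 0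

(each reading ± 0.3 percentage points)

* which of the two ends with the higher amount of G, in percent of the X charged ("neither" if they lie within 2 percentage points) (zeta / delta / neither)
* G at the end, in percent of the X charged, zeta
* G at the end, in percent of the X charged, delta

- percent here means X units held: one D counts as two
- the numbers in the tables scatter with a standard deviation of 0.3 percentage points
- steps thought possible: J + G -> L; J + E -> G; J -> Z; X + J -> E; 2 X -> D

In both runs the X readings die away, yet G stops at 14.1% in Sunday's run and tops out at 20.3% in Wednesday's. I take that plateau as the share of X that J captures, the rest going to D. Exponent 1 is my zero of the scale: every mM of J captures alike. The capture exponent n, the apparent order of the selectivity in [J], is the logarithm of the ratio of the plateaus over the logarithm of the ratio of [J], and it reads 0.751, less than that zero.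

The floor is the leaner run read at the same time, assuming more J captures no less: Sunday's at 60.0 min for delta, Wednesday's at 15.0 min for zeta. The ceiling scales the plateau of that run with exponent 1.

| flask | floor | with n | ceiling |
|---|---|---|---|
| delta | 14.1% | 16.2% | 16.9% |
| zeta | 17.5% | 28.0% | 31.2% |

The middle figure counts captured X, not finished G, and Wednesday's run still held 2.7% of X at 15.0 min, so I expect zeta somewhat below it.

The forecast says zeta, with 26% for zeta and 16% for delta: “The plateau therefore tracks the share of X captured by J”. Both lie inside the bracket, and its zeta stands lower than my middle figure.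

The flask gives zeta: zeta 25.5%, delta 16.4%, both inside the bracket too.

    J + G → L (k = 0.113 M⁻¹ min⁻¹)
    J + E → G (k = 7.44 M⁻¹ min⁻¹)
    J → Z (k = 0.0118 min⁻¹)
    X + J → E (k = 2.87 M⁻¹ min⁻¹)
    2 X → D (k = 35.4 M⁻¹ min⁻¹)

The pairing of X to D is what holds G down: with that step taken away, zeta ends at 69.3% of G instead of 25.5%. In zeta, G with L at 1.39% and E at 1.19% comes to 28.1%, against 28.0% from exponent 0.751. The neighbour of delta charged with 72 mM of J holds G and L of 32.9%, against 32.2% from the same exponent.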